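**Retrosynthetic overview**

1. The strategy rests on the oxolan-2-one ring: it carries trans benzyl groups on C3 (to ring B) and C4 (to ring A) beside a bare C5H2–O1, so C5 can be carried as a stereogenic menthyl acetal carbon that steers C4 and then C3 and is afterwards reduced back to CH2.
2. Key disconnections, both made in one flask on the preformed butenolide ring: C4–CH2(ring A) by 1,4-addition of a ring A 2-lithio-1,3-dithiane, and C3–CH2(ring B) by benzylation of the resulting enolate with a ring B benzylic bromide; no ring closes.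
3. Both aryl fragments come from one N-arylacetyl oxazolidinone made from 5-bromovanillin. An anti aldol with O-benzylvanillin gives the (7S,8S) arm of ring A and a syn aldol the (7S,8R) arm of ring B; each 1,3-diol is held as an acetonide.
4. Ring order: dithiane (step 2), the two 1,3-dioxanes (steps 8 and 11), the butenolide from furfural (steps 15 and 16). After the coupling the lactone is opened once to excise the acetal oxygen and re-closed (step 19), then deprotected.

Key step: step 17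

Assumption: the magnesium-chelated Z-enolate of the arylacetyl imide 8 is taken to react on the same face as N-propionyl oxazolidinones do (opposite the C4 benzyl group), so the (S)-auxiliary serves both the anti and the syn aldol.

Shorthand in names: ArA = 4-(benzyloxy)-3-[(4S,5S)-4-(4-(benzyloxy)-3-methoxyphenyl)-2,2-dimethyl-1,3-dioxan-5-yl]-5-methoxyphenyl; ArB = the same aryl group with the (4S,5R)-dioxane; Men = (1S,2R,5S)-2-isopropyl-5-methylcyclohexyl.

**Route**

Step 1
Reactants: 1 5-bromovanillin (3-bromo-4-hydroxy-5-methoxybenzaldehyde)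
Product: 2 4-(benzyloxy)-3-bromo-5-methoxybenzaldehyde
Conditions: BnBr, K2CO3, DMF, rt
Reagents that add atoms: benzyl bromide, BrCc1ccccc1
Why: Williamson etherification of the acidic phenol (para to the formyl group) installs the benzyl ether that tolerates every later step and falls to hydrogenolysis at the end.

Step 2
Reactants: 2 4-(benzyloxy)-3-bromo-5-methoxybenzaldehyde
Product: 3 2-[4-(benzyloxy)-3-bromo-5-methoxyphenyl]-1,3-dithiane
Conditions: HS(CH2)3SH, BF3·OEt2 (cat.), CH2Cl2, 0 °C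
Reagents that add atoms: propane-1,3-dithiol, SCCCS
Why: Lewis-acid-catalysed thioacetalisation of the aryl aldehyde is faster than benzyl ether cleavage at 0 °C and gives the dithiane that masks the aldehyde through the arm construction and later becomes the acyl-anion equivalent of ring A.

Step 3
Reactants: 3 2-[4-(benzyloxy)-3-bromo-5-methoxyphenyl]-1,3-dithiane
Product: 4 ethyl 2-[2-(benzyloxy)-5-(1,3-dithian-2-yl)-3-methoxyphenyl]acetate
Conditions: BrZnCH2CO2Et (THF solution), Pd2(dba)3 (cat.), XPhos (cat.), THF, 65 °C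
Reagents that add atoms: (2-ethoxy-2-oxoethyl)zinc bromide, CCOC(=O)C[Zn]Br
Why: Negishi-type cross-coupling of a Reformatsky zinc enolate (palladium-catalysed α-arylation of an ester) forms the aryl–CH2 bond under neutral conditions that leave the dithiane C–H and the benzyl ether alone, the bulky biarylphosphine letting zerovalent palladium insert into the electron-rich ortho-alkoxy C–Br bond.

Step 4
Reactants: 4 ethyl 2-[2-(benzyloxy)-5-(1,3-dithian-2-yl)-3-methoxyphenyl]acetate
Product: 5 2-[2-(benzyloxy)-5-(1,3-dithian-2-yl)-3-methoxyphenyl]acetic acid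
Conditions: LiOH, THF/MeOH/H2O, rt; then 1 M HCl to pH 3
Reagents that add atoms: lithium hydroxide, [Li+].[OH-]
Why: Saponification of the unhindered ethyl arylacetate (acyl–oxygen cleavage) and mild acidification give the free acid without touching the thioacetal or the benzyl ether.

Step 5
Reactants: 5 2-[2-(benzyloxy)-5-(1,3-dithian-2-yl)-3-methoxyphenyl]acetic acid; 6 (S)-4-benzyl-1,3-oxazolidin-2-one
Product: 8 (4S)-4-benzyl-3-{2-[2-(benzyloxy)-5-(1,3-dithian-2-yl)-3-methoxyphenyl]acetyl}-1,3-oxazolidin-2-one, via mixed pivalic anhydride 7 (not isolated)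
Conditions: PivCl, Et3N, THF, −20 °C; then 6, LiCl, rt
Reagents that add atoms: none
Why: N-acylation of the oxazolidinone through the mixed pivalic anhydride, activated by LiCl/Et3N, is the standard entry to arylacetyl imides and takes place at the less hindered arylacetyl carbonyl of 7.

Step 6
Reactants: 8 (4S)-4-benzyl-3-{2-[2-(benzyloxy)-5-(1,3-dithian-2-yl)-3-methoxyphenyl]acetyl}-1,3-oxazolidin-2-one; 9 O-benzylvanillin (4-(benzyloxy)-3-methoxybenzaldehyde)
Product: 11 (4S)-4-benzyl-3-{(2R,3S)-3-[4-(benzyloxy)-3-methoxyphenyl]-2-[2-(benzyloxy)-5-(1,3-dithian-2-yl)-3-methoxyphenyl]-3-hydroxypropanoyl}-1,3-oxazolidin-2-one, via O-trimethylsilyl ether 10 (not isolated)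
Conditions: MgCl2 (0.2 equiv), Et3N, TMSCl, EtOAc, rt; then 1 M HCl, THF, rt
Reagents that add atoms: none
Why: Magnesium-halide-catalysed direct anti-aldol addition of an N-acyl oxazolidinone: soft enolisation gives the chelated Z-enolate, the aldehyde adds through a boat-like transition state on the face opposite the auxiliary benzyl group, which sets C8 (2R in the imide) and C7 (3S) in the anti relationship, and silylation of the aldolate makes the addition irreversible before the silyl ether is hydrolysed on work-up.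

Step 7
Reactants: 11 anti aldol adduct (2R,3S)
Product: 12 (1S,2S)-1-[4-(benzyloxy)-3-methoxyphenyl]-2-[2-(benzyloxy)-5-(1,3-dithian-2-yl)-3-methoxyphenyl]propane-1,3-diol
Conditions: LiBH4, MeOH (1 equiv), THF, 0 °C
Reagents that add atoms: none
Why: LiBH4 reduces the exocyclic imide carbonyl chemoselectively (reductive removal of the auxiliary, which is recovered) and leaves C7 and C8 untouched, giving the 1,3-diol.

Step 8
Reactants: 12 (1S,2S)-diol
Product: 13 2-{4-(benzyloxy)-3-[(4S,5S)-4-(4-(benzyloxy)-3-methoxyphenyl)-2,2-dimethyl-1,3-dioxan-5-yl]-5-methoxyphenyl}-1,3-dithiane (ring A dithiane)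
Conditions: Me2C(OMe)2, PPTS (cat.), CH2Cl2, rt
Reagents that add atoms: 2,2-dimethoxypropane, COC(C)(C)OC
Why: Acid-catalysed transketalisation closes the six-membered isopropylidene ketal (both aryl groups equatorial in the trans-4,5-disubstituted dioxane) and removes both hydroxyl protons before the organolithium step.

Step 9
Reactants: 8 (4S)-4-benzyl-3-{2-[2-(benzyloxy)-5-(1,3-dithian-2-yl)-3-methoxyphenyl]acetyl}-1,3-oxazolidin-2-one; 9 O-benzylvanillin
Product: 16 (4S)-4-benzyl-3-{(2S,3S)-3-[4-(benzyloxy)-3-methoxyphenyl]-2-[2-(benzyloxy)-5-(1,3-dithian-2-yl)-3-methoxyphenyl]-3-hydroxypropanoyl}-1,3-oxazolidin-2-one, via Z-dibutylboron enolate 14 (not isolated), via dibutylboron aldolate 15 (not isolated)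
Conditions: Bu2BOTf, iPr2NEt, CH2Cl2, −78 → 0 °C; then 9, −78 → 0 °C; then pH 7 phosphate buffer, MeOH (no peroxide)
Reagents that add atoms: none
Why: Evans syn-aldol: the Z-boron enolate reacts through a closed chair (Zimmerman–Traxler) transition state in the dipole-minimised conformation of the auxiliary, so the aldehyde adds to the enolate face opposite to that used in step 6 and sets (2S,3S), the same C7 configuration with C8 inverted, while the peroxide-free work-up spares the dithiane.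

Step 10
Reactants: 16 syn aldol adduct (2S,3S)
Product: 17 (1S,2R)-1-[4-(benzyloxy)-3-methoxyphenyl]-2-[2-(benzyloxy)-5-(1,3-dithian-2-yl)-3-methoxyphenyl]propane-1,3-diol
Conditions: LiBH4, MeOH (1 equiv), THF, 0 °C
Reagents that add atoms: none
Why: Reductive removal of the auxiliary as in step 7, with hydride attack at the exocyclic imide carbonyl and no change at C7 or C8.

Step 11
Reactants: 17 (1S,2R)-diol
Product: 18 2-{4-(benzyloxy)-3-[(4S,5R)-4-(4-(benzyloxy)-3-methoxyphenyl)-2,2-dimethyl-1,3-dioxan-5-yl]-5-methoxyphenyl}-1,3-dithiane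
Conditions: Me2C(OMe)2, PPTS (cat.), CH2Cl2, rt
Reagents that add atoms: 2,2-dimethoxypropane, COC(C)(C)OC
Why: Transketalisation as in step 8; the syn diol gives the cis-4,5-diaryl dioxane, which still closes readily with one aryl group axial.

Step 12
Reactants: 18 ring B dithiane acetonide
Product: 19 4-(benzyloxy)-3-[(4S,5R)-4-(4-(benzyloxy)-3-methoxyphenyl)-2,2-dimethyl-1,3-dioxan-5-yl]-5-methoxybenzaldehyde
Conditions: MeI, CaCO3, MeCN/H2O, 45 °C
Reagents that add atoms: water, O
Why: Alkylative hydrolysis of the dithiane: S-methylation makes a sulfonium leaving group, the electron-rich arene assists ionisation and water captures the thionium ion, while CaCO3 keeps the medium near neutral so that the acetonide and benzyl ethers persist.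

Step 13
Reactants: 19 ring B aldehyde
Product: 20 {4-(benzyloxy)-3-[(4S,5R)-4-(4-(benzyloxy)-3-methoxyphenyl)-2,2-dimethyl-1,3-dioxan-5-yl]-5-methoxyphenyl}methanol
Conditions: NaBH4, MeOH/THF, 0 °C
Reagents that add atoms: none
Why: Borohydride reduction of the aryl aldehyde to the benzylic alcohol; nothing else in the molecule is reducible under these conditions.

Step 14
Reactants: 20 ring B benzylic alcohol
Product: 21 (4S,5R)-4-[4-(benzyloxy)-3-methoxyphenyl]-5-[2-(benzyloxy)-5-(bromomethyl)-3-methoxyphenyl]-2,2-dimethyl-1,3-dioxane (ring B bromide)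
Conditions: CBr4, PPh3, CH2Cl2, 0 °C; used directly
Reagents that add atoms: carbon tetrabromide, BrC(Br)(Br)Br
Why: Appel bromination converts the primary benzylic alcohol into the bromide by SN2 displacement of the alkoxyphosphonium under neutral conditions that do not ionise the acetonide.

Step 15
Reactants: 22 furfural
Product: 23 5-hydroxyfuran-2(5H)-one (racemic)
Conditions: O2, hν (visible light), rose bengal (cat.), MeOH, rt
Reagents that add atoms: oxygen, O=O
Why: Dye-sensitised photooxygenation: singlet oxygen adds [4+2] across the furan and methanolysis of the endoperoxide expels the formyl carbon as methyl formate, leaving the hydroxybutenolide.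

Step 16
Reactants: 23 5-hydroxyfuran-2(5H)-one; 24 (+)-menthol ((1S,2R,5S)-2-isopropyl-5-methylcyclohexan-1-ol)
Product: 25 (5S)-5-{[(1S,2R,5S)-2-isopropyl-5-methylcyclohexyl]oxy}furan-2(5H)-one
Conditions: camphorsulfonic acid (cat.), toluene, reflux (Dean–Stark); crystallisation from petroleum ether
Reagents that add atoms: none
Why: Acid-catalysed acetalisation of the cyclic pseudo-acid; the two C5 epimers interconvert under the acidic conditions and the (5S) epimer of the (1S,2R,5S)-menthyl series should crystallise, so crystallisation with re-equilibration of the mother liquor delivers the single diastereomer.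

Step 17
Reactants: 13 ring A dithiane; 25 (5S)-5-menthyloxybutenolide; 21 ring B bromide
Product: 28 (3S,4S,5S)-3-[(ArB)methyl]-4-[2-(ArA)-1,3-dithian-2-yl]-5-(MenO)oxolan-2-one, via 2-lithio dithiane 26 (not isolated), via lithium lactone enolate 27 (not isolated)
Conditions: n-BuLi, THF, −78 → −20 °C; then 25, −78 °C; then 21, DMPU, −78 → −20 °C
Reagents that add atoms: none
Why: n-BuLi removes the C2–H of dithiane 13 (the aryl- and sulfur-stabilised carbanion forms faster than any benzyl ether α-lithiation at low temperature), the soft 2-lithio-2-aryl-1,3-dithiane 26 adds 1,4 to butenolide 25, and the lithium enolate 27 is C-benzylated by bromide 21 (SN2) once DMPU is added. The closest known reaction type is the tandem conjugate addition–enolate alkylation of lithiated aryl dithianes with 5-alkoxyfuran-2(5H)-ones and benzylic bromides used for trans-dibenzylbutyrolactone lignans. No ring is closed; two C–C bonds form, C4–C(dithiane) and C3–CH2 of ring B. C4 is set by the (5S) acetal carbon, the nucleophile entering anti to the menthyloxy group (4S); C3 is set by C4, the bromide approaching the planar enolate anti to the bulky dithianyl group (3S, trans,trans). The step needs 1,4- over 1,2-addition (secured by the delocalised aryl dithianyl anion), C- over O-alkylation and mono-alkylation (lithium enolate, reactive electron-rich benzylic bromide, one equivalent), and tolerance of the acetonides and benzyl ethers, which carry no proton acidic enough to compete.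

Step 18
Reactants: 28 trans,trans dithianyl lactone acetal
Product: 29 (3S,4S,5S)-3-[(ArB)methyl]-4-[(ArA)methyl]-5-(MenO)oxolan-2-one
Conditions: NiCl2·6H2O, NaBH4, MeOH/THF, 0 °C
Reagents that add atoms: none
Why: Nickel boride formed from NiCl2 and NaBH4 hydrogenolyses both benzylic C–S bonds (reductive desulfurisation) at 0 °C, conditions under which aryl benzyl ethers, the acetonides and the lactone acetal are not reduced.

Step 19
Reactants: 29 desulfurised lactone acetal
Product: 32 (3S,4S)-3-[(ArB)methyl]-4-[(ArA)methyl]oxolan-2-one, via potassium formyl carboxylate 30 (not isolated), via potassium hydroxy carboxylate 31 (not isolated)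
Conditions: KOH, NaBH4, EtOH/H2O, rt; then 1 M HCl to pH 3, 0 °C → rt
Reagents that add atoms: none
Why: Hydroxide opens the pseudo-ester, the hemiacetal alkoxide expels menthol to give the aldehyde carboxylate, NaBH4 present from the start reduces the aldehyde before C4 can epimerise, and acidification closes the γ-hydroxy acid by 5-exo-trig lactonisation, so C5 returns as CH2 with C3 and C4 unchanged.

Step 20
Reactants: 32 bis-acetonide tetrabenzyl lactone
Product: 33 (3S,4S)-3-{4-(benzyloxy)-3-[(1S,2R)-1-(4-(benzyloxy)-3-methoxyphenyl)-1,3-dihydroxypropan-2-yl]-5-methoxybenzyl}-4-{4-(benzyloxy)-3-[(1S,2S)-1-(4-(benzyloxy)-3-methoxyphenyl)-1,3-dihydroxypropan-2-yl]-5-methoxybenzyl}oxolan-2-one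
Conditions: AcOH/H2O/THF, 40 °C
Reagents that add atoms: none
Why: Acid-catalysed hydrolysis of the two isopropylidene ketals proceeds by ionisation at the ketal carbon, which is faster than ionisation of the benzylic C7–O bonds in weak aqueous acid, and water is the only nucleophile, so C7 should keep its configuration and no C7 ether can form.

Step 21
Reactants: 33 tetra-O-benzyl tetrol lactone
Product: 34 CNP0113972.1, (3S,4S)-3-{4-hydroxy-3-[(1S,2R)-1,3-dihydroxy-1-(4-hydroxy-3-methoxyphenyl)propan-2-yl]-5-methoxybenzyl}-4-{4-hydroxy-3-[(1S,2S)-1,3-dihydroxy-1-(4-hydroxy-3-methoxyphenyl)propan-2-yl]-5-methoxybenzyl}oxolan-2-one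
Conditions: H2 (1 atm), 10% Pd/C, EtOAc/MeOH, rt
Reagents that add atoms: none
Why: Catalytic hydrogenolysis cleaves the four aryl benzyl ethers under neutral conditions, where O-benzyl cleavage is much faster than hydrogenolysis of the secondary benzylic C–OH bonds or reduction of the lactone.

**Compound list**

1 | 5-bromovanillin (3-bromo-4-hydroxy-5-methoxybenzaldehyde) | COc1cc(C=O)cc(Br)c1O | starting material
2 | 4-(benzyloxy)-3-bromo-5-methoxybenzaldehyde | COc1cc(C=O)cc(Br)c1OCc1ccccc1 | intermediate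
3 | 2-[4-(benzyloxy)-3-bromo-5-methoxyphenyl]-1,3-dithiane | COc1cc(C2SCCCS2)cc(Br)c1OCc1ccccc1 | intermediate
4 | ethyl 2-[2-(benzyloxy)-5-(1,3-dithian-2-yl)-3-methoxyphenyl]acetate | CCOC(=O)Cc1cc(C2SCCCS2)cc(OC)c1OCc1ccccc1 | intermediate
5 | 2-[2-(benzyloxy)-5-(1,3-dithian-2-yl)-3-methoxyphenyl]acetic acid | OC(=O)Cc1cc(C2SCCCS2)cc(OC)c1OCc1ccccc1 | intermediate
6 | (S)-4-benzyl-1,3-oxazolidin-2-one | O=C1N[C@@H](Cc2ccccc2)CO1 | starting material
7 | mixed anhydride of acid 5 with pivalic acid (formed in situ) | CC(C)(C)C(=O)OC(=O)Cc1cc(C2SCCCS2)cc(OC)c1OCc1ccccc1 | intermediate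
8 | (4S)-4-benzyl-3-{2-[2-(benzyloxy)-5-(1,3-dithian-2-yl)-3-methoxyphenyl]acetyl}-1,3-oxazolidin-2-one | O=C(Cc1cc(C2SCCCS2)cc(OC)c1OCc1ccccc1)N1[C@@H](Cc2ccccc2)COC1=O | intermediate
9 | O-benzylvanillin (4-(benzyloxy)-3-methoxybenzaldehyde) | COc1cc(C=O)ccc1OCc1ccccc1 | starting material
10 | O-trimethylsilyl ether of anti aldol adduct 11 (formed in situ) | COc1cc([C@@H](O[Si](C)(C)C)[C@H](C(=O)N2[C@@H](Cc3ccccc3)COC2=O)c2cc(C3SCCCS3)cc(OC)c2OCc2ccccc2)ccc1OCc1ccccc1 | intermediate
11 | (4S)-4-benzyl-3-{(2R,3S)-3-[4-(benzyloxy)-3-methoxyphenyl]-2-[2-(benzyloxy)-5-(1,3-dithian-2-yl)-3-methoxyphenyl]-3-hydroxypropanoyl}-1,3-oxazolidin-2-one (anti adduct) | COc1cc([C@@H](O)[C@H](C(=O)N2[C@@H](Cc3ccccc3)COC2=O)c2cc(C3SCCCS3)cc(OC)c2OCc2ccccc2)ccc1OCc1ccccc1 | intermediate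
12 | (1S,2S)-1-[4-(benzyloxy)-3-methoxyphenyl]-2-[2-(benzyloxy)-5-(1,3-dithian-2-yl)-3-methoxyphenyl]propane-1,3-diol | COc1cc([C@@H](O)[C@H](CO)c2cc(C3SCCCS3)cc(OC)c2OCc2ccccc2)ccc1OCc1ccccc1 | intermediate
13 | 2-{4-(benzyloxy)-3-[(4S,5S)-4-(4-(benzyloxy)-3-methoxyphenyl)-2,2-dimethyl-1,3-dioxan-5-yl]-5-methoxyphenyl}-1,3-dithiane (ring A dithiane) | COc1cc([C@@H](OC(C)(C)OC4)[C@H]4c2cc(C3SCCCS3)cc(OC)c2OCc2ccccc2)ccc1OCc1ccccc1 | intermediate
14 | Z-dibutylboron enolate of imide 8 (formed in situ) | CCCCB(CCCC)O/C(=C\c1cc(C2SCCCS2)cc(OC)c1OCc1ccccc1)N1[C@@H](Cc2ccccc2)COC1=O | intermediate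
15 | O-dibutylboron aldolate of syn adduct 16 (formed in situ) | COc1cc(C2SCCCS2)cc([C@H](C(=O)N3[C@@H](Cc4ccccc4)COC3=O)[C@H](OB(CCCC)CCCC)c3ccc(OCc4ccccc4)c(OC)c3)c1OCc1ccccc1 | intermediate
16 | (4S)-4-benzyl-3-{(2S,3S)-3-[4-(benzyloxy)-3-methoxyphenyl]-2-[2-(benzyloxy)-5-(1,3-dithian-2-yl)-3-methoxyphenyl]-3-hydroxypropanoyl}-1,3-oxazolidin-2-one (syn adduct) | COc1cc(C2SCCCS2)cc([C@H](C(=O)N3[C@@H](Cc4ccccc4)COC3=O)[C@H](O)c3ccc(OCc4ccccc4)c(OC)c3)c1OCc1ccccc1 | intermediate
17 | (1S,2R)-1-[4-(benzyloxy)-3-methoxyphenyl]-2-[2-(benzyloxy)-5-(1,3-dithian-2-yl)-3-methoxyphenyl]propane-1,3-diol | COc1cc(C2SCCCS2)cc([C@H](CO)[C@H](O)c3ccc(OCc4ccccc4)c(OC)c3)c1OCc1ccccc1 | intermediate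
18 | 2-{4-(benzyloxy)-3-[(4S,5R)-4-(4-(benzyloxy)-3-methoxyphenyl)-2,2-dimethyl-1,3-dioxan-5-yl]-5-methoxyphenyl}-1,3-dithiane | COc1cc(C2SCCCS2)cc([C@H](COC(C)(C)O5)[C@H]5c3ccc(OCc4ccccc4)c(OC)c3)c1OCc1ccccc1 | intermediate
19 | 4-(benzyloxy)-3-[(4S,5R)-4-(4-(benzyloxy)-3-methoxyphenyl)-2,2-dimethyl-1,3-dioxan-5-yl]-5-methoxybenzaldehyde | COc1cc(C=O)cc([C@H](COC(C)(C)O5)[C@H]5c3ccc(OCc4ccccc4)c(OC)c3)c1OCc1ccccc1 | intermediate
20 | {4-(benzyloxy)-3-[(4S,5R)-4-(4-(benzyloxy)-3-methoxyphenyl)-2,2-dimethyl-1,3-dioxan-5-yl]-5-methoxyphenyl}methanol | COc1cc(CO)cc([C@H](COC(C)(C)O5)[C@H]5c3ccc(OCc4ccccc4)c(OC)c3)c1OCc1ccccc1 | intermediate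
21 | (4S,5R)-4-[4-(benzyloxy)-3-methoxyphenyl]-5-[2-(benzyloxy)-5-(bromomethyl)-3-methoxyphenyl]-2,2-dimethyl-1,3-dioxane (ring B bromide) | COc1cc(CBr)cc([C@H](COC(C)(C)O5)[C@H]5c3ccc(OCc4ccccc4)c(OC)c3)c1OCc1ccccc1 | intermediate
22 | furfural | O=Cc1ccco1 | starting material
23 | 5-hydroxyfuran-2(5H)-one (racemic) | OC1OC(=O)C=C1 | intermediate
24 | (+)-menthol ((1S,2R,5S)-2-isopropyl-5-methylcyclohexan-1-ol) | C[C@H]1CC[C@@H]([C@H](C1)O)C(C)C | starting material
25 | (5S)-5-{[(1S,2R,5S)-2-isopropyl-5-methylcyclohexyl]oxy}furan-2(5H)-one | O=C1C=C[C@@H](O[C@H]2C[C@@H](C)CC[C@@H]2C(C)C)O1 | intermediate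
26 | 2-lithio-2-(ArA)-1,3-dithiane (formed in situ) | COc1cc([C@@H](OC(C)(C)OC4)[C@H]4c2cc(C3([Li])SCCCS3)cc(OC)c2OCc2ccccc2)ccc1OCc1ccccc1 | intermediate
27 | lithium (4S,5S)-4-[2-(ArA)-1,3-dithian-2-yl]-5-(MenO)-4,5-dihydrofuran-2-olate (formed in situ) | COc1cc([C@@H](OC(C)(C)OC4)[C@H]4c2cc(C3(SCCCS3)[C@@H]5[C@@H](O[C@H]6C[C@@H](C)CC[C@@H]6C(C)C)OC(O[Li])=C5)cc(OC)c2OCc2ccccc2)ccc1OCc1ccccc1 | intermediate
28 | (3S,4S,5S)-3-[(ArB)methyl]-4-[2-(ArA)-1,3-dithian-2-yl]-5-(MenO)oxolan-2-one | COc1cc([C@@H](OC(C)(C)OC4)[C@H]4c2cc(C3(SCCCS3)[C@@H]5[C@@H](O[C@H]6C[C@@H](C)CC[C@@H]6C(C)C)OC(=O)[C@H]5Cc5cc(OC)c(OCc6ccccc6)c([C@H](COC(C)(C)O7)[C@H]7c6ccc(OCc7ccccc7)c(OC)c6)c5)cc(OC)c2OCc2ccccc2)ccc1OCc1ccccc1 | intermediate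
29 | (3S,4S,5S)-3-[(ArB)methyl]-4-[(ArA)methyl]-5-(MenO)oxolan-2-one | COc1cc([C@@H](OC(C)(C)OC4)[C@H]4c2cc(C[C@@H]5[C@@H](O[C@H]6C[C@@H](C)CC[C@@H]6C(C)C)OC(=O)[C@H]5Cc5cc(OC)c(OCc6ccccc6)c([C@H](COC(C)(C)O7)[C@H]7c6ccc(OCc7ccccc7)c(OC)c6)c5)cc(OC)c2OCc2ccccc2)ccc1OCc1ccccc1 | intermediate
30 | potassium (2S,3S)-2-[(ArB)methyl]-3-[(ArA)methyl]-4-oxobutanoate (formed in situ) | COc1cc([C@@H](OC(C)(C)OC4)[C@H]4c2cc(C[C@H](C=O)[C@H](Cc5cc(OC)c(OCc6ccccc6)c([C@H](COC(C)(C)O7)[C@H]7c6ccc(OCc7ccccc7)c(OC)c6)c5)C(=O)[O-])cc(OC)c2OCc2ccccc2)ccc1OCc1ccccc1.[K+] | intermediate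
31 | potassium (2S,3S)-4-hydroxy-2-[(ArB)methyl]-3-[(ArA)methyl]butanoate (formed in situ) | COc1cc([C@@H](OC(C)(C)OC4)[C@H]4c2cc(C[C@H](CO)[C@H](Cc5cc(OC)c(OCc6ccccc6)c([C@H](COC(C)(C)O7)[C@H]7c6ccc(OCc7ccccc7)c(OC)c6)c5)C(=O)[O-])cc(OC)c2OCc2ccccc2)ccc1OCc1ccccc1.[K+] | intermediate
32 | (3S,4S)-3-[(ArB)methyl]-4-[(ArA)methyl]oxolan-2-one | COc1cc([C@@H](OC(C)(C)OC4)[C@H]4c2cc(C[C@@H]5COC(=O)[C@H]5Cc5cc(OC)c(OCc6ccccc6)c([C@H](COC(C)(C)O7)[C@H]7c6ccc(OCc7ccccc7)c(OC)c6)c5)cc(OC)c2OCc2ccccc2)ccc1OCc1ccccc1 | intermediate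
33 | (3S,4S)-3-{4-(benzyloxy)-3-[(1S,2R)-1-(4-(benzyloxy)-3-methoxyphenyl)-1,3-dihydroxypropan-2-yl]-5-methoxybenzyl}-4-{4-(benzyloxy)-3-[(1S,2S)-1-(4-(benzyloxy)-3-methoxyphenyl)-1,3-dihydroxypropan-2-yl]-5-methoxybenzyl}oxolan-2-one | COc1cc([C@@H](O)[C@H](CO)c2cc(C[C@@H]3COC(=O)[C@H]3Cc3cc(OC)c(OCc4ccccc4)c([C@H](CO)[C@H](O)c4ccc(OCc5ccccc5)c(OC)c4)c3)cc(OC)c2OCc2ccccc2)ccc1OCc1ccccc1 | intermediate
34 | CNP0113972.1 | COc1cc([C@@H](O)[C@H](CO)c2cc(C[C@@H]3COC(=O)[C@H]3Cc3cc(OC)c(O)c([C@H](CO)[C@H](O)c4ccc(O)c(OC)c4)c3)cc(OC)c2O)ccc1O | target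

**Step count and risk**

Total steps: 21. Longest linear sequence: 16 steps (steps 1–5, 9–14, 17–21).

Steps most likely to fail:

1. Step 17. The C-benzylation of enolate 27 may stall, because the nucleophilic carbon sits beside the quaternary dithianyl centre; the enolate is then protonated on work-up and the sensitive benzylic bromide is lost. The fallback splits the coupling into two known operations, sets out from 13 (with 25) and rejoins the route at 29. Enolate 27 is quenched with aqueous NH4Cl to isolate the conjugate adduct (4S,5S)-4-[2-(ArA)-1,3-dithian-2-yl]-5-(MenO)oxolan-2-one F1. This is desulfurised with NiCl2·6H2O/NaBH4 to (4S,5S)-4-[(ArA)methyl]-5-(MenO)oxolan-2-one F2. The enolate of F2, now flanked only by a CH2Ar group, is generated with LDA in THF/DMPU at −78 °C and alkylated with bromide 21 anti to the C4 benzyl group, which gives 29.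

2. Step 6. The anti selectivity may erode, or the adduct may epimerise at the acidic C8–H or revert by retro-aldol under Et3N, because an arylacetyl imide is more acidic and more hindered than the usual propionyl imide. The fallback relies on substrate-controlled diastereoselection plus resolution, sets out from acid 5 and rejoins at diol 12. In an Ivanov reaction, the magnesium enediolate of 5 (iPrMgCl, 2 equiv, THF) adds to 9 through a chair transition state to give the racemic anti acid rac-(2R,3S)-3-[4-(benzyloxy)-3-methoxyphenyl]-2-[2-(benzyloxy)-5-(1,3-dithian-2-yl)-3-methoxyphenyl]-3-hydroxypropanoic acid F3. Classical resolution by crystallisation of its salt with an enantiopure 1-phenylethylamine (or preparative chiral chromatography) gives the (2R,3S)-acid F4. Reduction of F4 with LiAlH4 in THF gives 12.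

3. Step 3. The thioacetal sulfur atoms may bind palladium and slow oxidative addition into the hindered, electron-rich C–Br bond, so that the zinc enolate self-condenses before it couples. The fallback takes sulfur out of the catalytic step, sets out from 2 and rejoins at 4. The aldehyde is masked as 2-[4-(benzyloxy)-3-bromo-5-methoxyphenyl]-1,3-dioxolane F5 (ethylene glycol, TsOH, toluene, Dean–Stark). The same Reformatsky–Negishi coupling on this sulfur-free bromide gives ethyl 2-[2-(benzyloxy)-5-(1,3-dioxolan-2-yl)-3-methoxyphenyl]acetate F6. Transthioacetalisation of F6 with propane-1,3-dithiol and BF3·OEt2 converts the dioxolane directly into the dithiane and gives 4.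

**Further compounds**

F1 | step 17 | (4S,5S)-4-[2-(ArA)-1,3-dithian-2-yl]-5-(MenO)oxolan-2-one | COc1cc([C@@H](OC(C)(C)OC4)[C@H]4c2cc(C3(SCCCS3)[C@@H]5[C@@H](O[C@H]6C[C@@H](C)CC[C@@H]6C(C)C)OC(=O)C5)cc(OC)c2OCc2ccccc2)ccc1OCc1ccccc1
F2 | step 17 | (4S,5S)-4-[(ArA)methyl]-5-(MenO)oxolan-2-one | COc1cc([C@@H](OC(C)(C)OC4)[C@H]4c2cc(C[C@@H]5[C@@H](O[C@H]6C[C@@H](C)CC[C@@H]6C(C)C)OC(=O)C5)cc(OC)c2OCc2ccccc2)ccc1OCc1ccccc1
F3 | step 6 | rac-(2R,3S)-3-[4-(benzyloxy)-3-methoxyphenyl]-2-[2-(benzyloxy)-5-(1,3-dithian-2-yl)-3-methoxyphenyl]-3-hydroxypropanoic acid (racemate, both enantiomers written) | COc1cc([C@@H](O)[C@H](C(=O)O)c2cc(C3SCCCS3)cc(OC)c2OCc2ccccc2)ccc1OCc1ccccc1.COc1cc([C@H](O)[C@@H](C(=O)O)c2cc(C3SCCCS3)cc(OC)c2OCc2ccccc2)ccc1OCc1ccccc1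
F4 | step 6 | (2R,3S)-3-[4-(benzyloxy)-3-methoxyphenyl]-2-[2-(benzyloxy)-5-(1,3-dithian-2-yl)-3-methoxyphenyl]-3-hydroxypropanoic acid | COc1cc([C@@H](O)[C@H](C(=O)O)c2cc(C3SCCCS3)cc(OC)c2OCc2ccccc2)ccc1OCc1ccccc1
F5 | step 3 | 2-[4-(benzyloxy)-3-bromo-5-methoxyphenyl]-1,3-dioxolane | COc1cc(C2OCCO2)cc(Br)c1OCc1ccccc1
F6 | step 3 | ethyl 2-[2-(benzyloxy)-5-(1,3-dioxolan-2-yl)-3-methoxyphenyl]acetate | CCOC(=O)Cc1cc(C2OCCO2)cc(OC)c1OCc1ccccc1
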